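**Plan**

- Numbering: friedodrimane skeleton C1–C11 (C4 bears the exocyclic CH2, C5 and C10 are the ring-fusion carbons, C8 is CHMe, C9 is quaternary, C11 is the benzylic CH2); arene C1'–C6' (C1' on C11, C2' sulfate, C3' OH, C5' CH2OH).
- Retrosynthetic cuts, in order: S–O2', C4=CH2, C8–C9 (ring B), C5–C6, C10–C9, the B–C9/H–C11 pair across a C9≡C11 alkyne, C11–C1'.
- Forward: the arene becomes an arylpropyne and then an alkenylboronate; this is joined at C10 to ring A (2-methylcyclohexenone); the four-carbon chain goes onto C5; ring B is closed last between C8 and C9; then methylenation, sulfation, desilylation.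
- Enabling feature: C9 is a quaternary ring-B carbon carrying CH3 and CH2–aryl and bonded to C8H(CH3). This array is what remains when a C8 radical adds to the methyl-bearing carbon of a C9=C11H–aryl alkene held on C10 and the benzylic C11 radical is reduced.
- Stereochemistry: C10 from the (R)-BINAP–rhodium conjugate addition, C5 from enolate alkylation anti to the C10 substituent, C8 and C9 from the chair-like radical ring closure.

Key step: step 10

Assumption: the sulfate monoesters 20 and 21 are written as neutral hydrogen sulfates, as in the target formula; in practice they would be handled as pyridinium or sodium salts.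

Abbreviations: Ar = 2-(methoxymethoxy)-3-(triisopropylsilyloxy)-5-[(triisopropylsilyloxy)methyl]phenyl (C1' is the point of attachment); TIPS = Si(i-Pr)3; MOM = CH2OCH3.

**Route**

Step 1
Reactants: 1 3-bromo-4,5-dihydroxybenzaldehyde
Product: 2 3-bromo-5-hydroxy-4-(methoxymethoxy)benzaldehyde
Conditions: MOMCl (1.05 equiv), i-Pr2NEt (1.1 equiv), CH2Cl2/DMF, 0 °C
Reagents that add atoms: chloromethyl methyl ether, COCCl
Why: Phenol O-alkylation; the 4-OH, para to the formyl group and ortho to bromine, is the more acidic phenol and should be etherified selectively with one equivalent of base, as in 4-O-selective alkylations of 3,4-dihydroxybenzaldehydes.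

Step 2
Reactants: 2 3-bromo-5-hydroxy-4-(methoxymethoxy)benzaldehyde
Product: 3 3-bromo-5-(hydroxymethyl)-2-(methoxymethoxy)phenol
Conditions: NaBH4, MeOH, 0 °C
Reagents that add atoms: none
Why: Borohydride reduction of the aldehyde; aryl bromide, MOM ether and phenol are not touched.

Step 3
Reactants: 3 3-bromo-5-(hydroxymethyl)-2-(methoxymethoxy)phenol
Product: 4 Ar–Br (bis-TIPS ether of 3)
Conditions: TIPSCl (2.4 equiv), imidazole, DMF, rt to 40 °C
Reagents that add atoms: chlorotriisopropylsilane, CC(C)[Si](Cl)(C(C)C)C(C)C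
Why: Silylation of the phenol and the primary alcohol; TIPS is chosen because aryl TIPS ethers should survive the basic steps ahead and both come off together with fluoride at the end.

Step 4
Reactants: 4 Ar–Br; 5 propyne
Product: 6 Ar–C≡C–CH3 (1-aryl-1-propyne)
Conditions: PdCl2(PPh3)2, CuI, Et3N, DMF, propyne (3 equiv), 80 °C, sealed vessel
Reagents that add atoms: none
Why: Sonogashira coupling of the aryl bromide with the terminal alkyne forms the C1'–C11 bond.

Step 5
Reactants: 6 Ar–C≡C–CH3
Product: 7 pinacol (Z)-alkenylboronate Ar–CH=C(CH3)–Bpin (boron cis to the vinylic hydrogen, aryl cis to methyl)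
Conditions: CuCl, NaOt-Bu, PPh3 (all catalytic), B2pin2, MeOH (2 equiv), THF, rt
Reagents that add atoms: bis(pinacolato)diboron, CC1(C)OB(OC1(C)C)B1OC(C)(C)C(C)(C)O1
Why: Copper-catalysed formal hydroboration (syn borylcupration, then protonolysis by methanol) places boron on the alkyne carbon remote from the aryl group, which fixes the alkene geometry needed later.

Step 6
Reactants: 7 alkenylboronate; 8 2-methylcyclohex-2-en-1-one
Product: 9 (3R)-2-methyl-3-[(E)-1-Ar-prop-1-en-2-yl]cyclohexan-1-one (mixture of C2 epimers)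
Conditions: [Rh(OH)(cod)]2 (3 mol %), (R)-BINAP (7 mol %), 8 (3 equiv), K3PO4 (0.5 equiv), dioxane/H2O 10:1, 60 °C
Reagents that add atoms: none
Why: Hayashi–Miyaura conjugate addition: the alkenyl group passes from boron to rhodium and inserts into the enone, and the (R)-BINAP complex should attack the face that gives 3R (the sense known for cyclohex-2-enone), while the slower α-methyl enone is compensated by using it in excess; the C2 epimers formed on protonation converge in step 7.

Step 7
Reactants: 9 (3R)-ketone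
Product: 11 trimethylsilyl enol ether of 9 with the C4=C5 (tetrasubstituted) double bond, via bromomagnesium enolate 10 (not isolated)
Conditions: i-Pr2NMgBr (from i-Pr2NH and EtMgBr), Et2O, rt; then Me3SiCl, Et3N, HMPA, rt
Reagents that add atoms: chlorotrimethylsilane, C[Si](C)(C)Cl
Why: Thermodynamic enolisation with the magnesium amide equilibrates toward the more substituted enolate, which is silylated in the flask; C10 is not enolisable and keeps its configuration.

Step 8
Reactants: 12 1,3-dibromobutane
Product: 13 3-bromo-1-iodobutane (racemic)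
Conditions: NaI (1.0 equiv), acetone, rt; distillation
Reagents that add atoms: sodium iodide, [Na+].[I-]
Why: Finkelstein exchange; iodide displaces the primary bromide much faster than the secondary one while NaBr precipitates.

Step 9
Reactants: 11 silyl enol ether; 13 3-bromo-1-iodobutane
Product: 15 (2S,3S)-2-(3-bromobutyl)-2-methyl-3-[(E)-1-Ar-prop-1-en-2-yl]cyclohexan-1-one (both epimers at CHBr), via lithium enolate 14 (not isolated)
Conditions: MeLi (1.0 equiv), THF, 0 °C to rt; then HMPA, 13 (3 equiv), −78 to −20 °C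
Reagents that add atoms: none
Why: Regiospecific enolate generation by Si–O cleavage and C-alkylation at the primary iodide; the electrophile enters C5 axially and anti to the pseudoaxial C10 alkenyl group, so the new chain is trans to it and the C5 methyl cis (the future trans ring fusion), and the secondary bromide is too slow to compete at low temperature.

Step 10
Reactants: 15 bromo ketone
Product: 16 (4aS,5R,6S,8aS)-5-(Ar-methyl)-5,6,8a-trimethyl-octahydronaphthalen-1(2H)-one (trans-decalin C4 ketone with C8 and C9 set)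
Conditions: (Me3Si)3SiH (1.5 equiv) and AIBN (0.3 equiv) added over 10 h to 15 in benzene (5 mM), 80 °C
Reagents that add atoms: none
Why: (Me3Si)3Si• takes bromine from C8, the secondary C8 radical adds to C9 (the methyl-bearing carbon of the C9=C11 styrene), and the benzylic C11 radical abstracts hydrogen from the silane and carries the chain; the closest known type is the reductive cyclisation of alkyl halides onto styrenes with tin or silicon hydrides, which has also been used to make quaternary carbons. Ring B closes in the 6-exo-trig mode, preferred over 7-endo because only it gives a benzylic radical and because C11 carries the aryl group. C8 is set in a chair-like transition state built on the preset trans C5/C10 pair, in which the C8 methyl sits equatorial, so both bromide epimers should converge on 8S with that methyl cis to the C9 methyl. C9 is set by the alkene reacting in the conformation with C10–H eclipsing C9=C11 and from the face turned toward C5, so the arylvinyl end lies equatorial, away from the axial C5 methyl, and becomes the equatorial CH2Ar while the C9 methyl ends axial (9R). The step needs ring closure to outrun hydrogen transfer from the silane, which slow addition at high dilution and 80 °C should secure, and to outrun 1,5-hydrogen shift from C10–H, against which only the benzylic activation of the acceptor works. C4 is kept as a ketone on purpose, since a C4 methylene would offer the radical a competing 6-endo path, and the MOM and TIPS ethers are inert to silyl radicals.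

Step 11
Reactants: 16 decalin ketone
Product: 17 C4-methylidene compound (exocyclic alkene, aryl still MOM/TIPS protected)
Conditions: Ph3PCH3Br (4 equiv), KOt-Bu (3.8 equiv), toluene, 90 °C
Reagents that add atoms: methyltriphenylphosphonium bromide, C[P+](c1ccccc1)(c1ccccc1)c1ccccc1.[Br-]
Why: Wittig methylenation; excess ylide at elevated temperature is the usual answer to a ketone flanked by a quaternary carbon, and no enolisable stereocentre is adjacent.

Step 12
Reactants: 17 methylidene compound
Product: 19 O2' phenol (TIPS ethers intact), via aryl trimethylsilyl ether 18 (not isolated)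
Conditions: Me3SiOTf, 2,2'-bipyridyl, CH2Cl2, 0 °C to rt; then H2O
Reagents that add atoms: none
Why: Silyl triflate–bipyridyl cleavage of an aromatic MOM ether, which passes through the aryl silyl ether and is hydrolysed on work-up; the buffered, non-protic medium should spare the exocyclic alkene and the TIPS ethers.

Step 13
Reactants: 19 phenol
Product: 20 O2' hydrogen sulfate (bis-TIPS ether)
Conditions: SO3·pyridine (5 equiv), pyridine, rt to 40 °C
Reagents that add atoms: sulfur trioxide–pyridine complex, O=S(=O)=O.c1ccncc1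
Why: O-Sulfation of the only free hydroxyl group; weakly basic pyridine should not move the neighbouring TIPS group.

Step 14
Reactants: 20 protected sulfate
Product: 21 target, 2-hydroxy-4-(hydroxymethyl)-6-{[(1R,2S,4aS,8aS)-1,2,4a-trimethyl-5-methylidenedecahydronaphthalen-1-yl]methyl}phenyl hydrogen sulfate
Conditions: Bu4NF (3 equiv), THF, 0 °C to rt; Na+ ion exchange
Reagents that add atoms: none
Why: Fluoride cleaves the aryl and the benzylic TIPS ether; aryl sulfate monoesters are stable to fluoride and mild base.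

**Compound list**

1 | 3-bromo-4,5-dihydroxybenzaldehyde | O=Cc1cc(O)c(O)c(Br)c1 | starting material
2 | 3-bromo-5-hydroxy-4-(methoxymethoxy)benzaldehyde | O=Cc1cc(O)c(OCOC)c(Br)c1 | intermediate
3 | 3-bromo-5-(hydroxymethyl)-2-(methoxymethoxy)phenol | OCc1cc(O)c(OCOC)c(Br)c1 | intermediate
4 | 1-bromo-2-(methoxymethoxy)-3-(triisopropylsilyloxy)-5-[(triisopropylsilyloxy)methyl]benzene (Ar–Br) | Brc1cc(CO[Si](C(C)C)(C(C)C)C(C)C)cc(O[Si](C(C)C)(C(C)C)C(C)C)c1OCOC | intermediate
5 | propyne | CC#C | starting material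
6 | 2-(methoxymethoxy)-1-(prop-1-yn-1-yl)-3-(triisopropylsilyloxy)-5-[(triisopropylsilyloxy)methyl]benzene | CC#Cc1cc(CO[Si](C(C)C)(C(C)C)C(C)C)cc(O[Si](C(C)C)(C(C)C)C(C)C)c1OCOC | intermediate
7 | 2-[(Z)-1-Ar-prop-1-en-2-yl]-4,4,5,5-tetramethyl-1,3,2-dioxaborolane (B cis to vinylic H) | C/C(B1OC(C)(C)C(C)(C)O1)=C\c1cc(CO[Si](C(C)C)(C(C)C)C(C)C)cc(O[Si](C(C)C)(C(C)C)C(C)C)c1OCOC | intermediate
8 | 2-methylcyclohex-2-en-1-one | CC1=CCCCC1=O | starting material
9 | (3R)-2-methyl-3-[(E)-1-Ar-prop-1-en-2-yl]cyclohexan-1-one (C2 epimers) | O=C1CCC[C@@H](/C(C)=C/c2cc(CO[Si](C(C)C)(C(C)C)C(C)C)cc(O[Si](C(C)C)(C(C)C)C(C)C)c2OCOC)C1C | intermediate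
10 | bromomagnesium (3S)-2-methyl-3-[(E)-1-Ar-prop-1-en-2-yl]cyclohex-1-en-1-olate (not isolated) | Br[Mg]OC1=C(C)[C@H](/C(C)=C/c2cc(CO[Si](C(C)C)(C(C)C)C(C)C)cc(O[Si](C(C)C)(C(C)C)C(C)C)c2OCOC)CCC1 | intermediate
11 | trimethyl{[(3S)-2-methyl-3-[(E)-1-Ar-prop-1-en-2-yl]cyclohex-1-en-1-yl]oxy}silane | C[Si](C)(C)OC1=C(C)[C@H](/C(C)=C/c2cc(CO[Si](C(C)C)(C(C)C)C(C)C)cc(O[Si](C(C)C)(C(C)C)C(C)C)c2OCOC)CCC1 | intermediate
12 | 1,3-dibromobutane | CC(Br)CCBr | starting material
13 | 3-bromo-1-iodobutane | CC(Br)CCI | intermediate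
14 | lithium (3S)-2-methyl-3-[(E)-1-Ar-prop-1-en-2-yl]cyclohex-1-en-1-olate (not isolated) | [Li]OC1=C(C)[C@H](/C(C)=C/c2cc(CO[Si](C(C)C)(C(C)C)C(C)C)cc(O[Si](C(C)C)(C(C)C)C(C)C)c2OCOC)CCC1 | intermediate
15 | (2S,3S)-2-(3-bromobutyl)-2-methyl-3-[(E)-1-Ar-prop-1-en-2-yl]cyclohexan-1-one (CHBr epimers) | O=C1CCC[C@@H](/C(C)=C/c2cc(CO[Si](C(C)C)(C(C)C)C(C)C)cc(O[Si](C(C)C)(C(C)C)C(C)C)c2OCOC)[C@]1(C)CCC(C)Br | intermediate
16 | (4aS,5R,6S,8aS)-5-(Ar-methyl)-5,6,8a-trimethyl-3,4,4a,5,6,7,8,8a-octahydronaphthalen-1(2H)-one | O=C1CCC[C@H]2[C@](C)(Cc3cc(CO[Si](C(C)C)(C(C)C)C(C)C)cc(O[Si](C(C)C)(C(C)C)C(C)C)c3OCOC)[C@@H](C)CC[C@]12C | intermediate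
17 | (1R,2S,4aS,8aS)-1-(Ar-methyl)-1,2,4a-trimethyl-5-methylidenedecahydronaphthalene | C=C1CCC[C@H]2[C@](C)(Cc3cc(CO[Si](C(C)C)(C(C)C)C(C)C)cc(O[Si](C(C)C)(C(C)C)C(C)C)c3OCOC)[C@@H](C)CC[C@]12C | intermediate
18 | O2' trimethylsilyl ether of 19 (not isolated) | C=C1CCC[C@H]2[C@](C)(Cc3cc(CO[Si](C(C)C)(C(C)C)C(C)C)cc(O[Si](C(C)C)(C(C)C)C(C)C)c3O[Si](C)(C)C)[C@@H](C)CC[C@]12C | intermediate
19 | 2-(triisopropylsilyloxy)-4-[(triisopropylsilyloxy)methyl]-6-{[(1R,2S,4aS,8aS)-1,2,4a-trimethyl-5-methylidenedecahydronaphthalen-1-yl]methyl}phenol | C=C1CCC[C@H]2[C@](C)(Cc3cc(CO[Si](C(C)C)(C(C)C)C(C)C)cc(O[Si](C(C)C)(C(C)C)C(C)C)c3O)[C@@H](C)CC[C@]12C | intermediate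
20 | hydrogen sulfate of phenol 19 | C=C1CCC[C@H]2[C@](C)(Cc3cc(CO[Si](C(C)C)(C(C)C)C(C)C)cc(O[Si](C(C)C)(C(C)C)C(C)C)c3OS(=O)(=O)O)[C@@H](C)CC[C@]12C | intermediate
21 | 2-hydroxy-4-(hydroxymethyl)-6-{[(1R,2S,4aS,8aS)-1,2,4a-trimethyl-5-methylidenedecahydronaphthalen-1-yl]methyl}phenyl hydrogen sulfate | C=C1CCC[C@H]2[C@](C)(Cc3cc(CO)cc(O)c3OS(=O)(=O)O)[C@@H](C)CC[C@]12C | target

**Step count**

Total: 14 steps. Longest linear sequence: 13 steps (steps 1–7 and 9–14, from 1).

**Steps most likely to fail**

1. Step 10 (radical ring closure). Hydrogen transfer from the silane to the C8 radical may come before ring closure, the radical may shift a hydrogen from the allylic C10–H, or attack may occur on the other alkene face and give the C9 epimer. Fallback: generate the same C8 radical from a terminal alkene by metal-hydride hydrogen atom transfer, where no fast stoichiometric hydrogen donor is present. Setting out from silyl enol ether 11, lithium enolate 14 is alkylated with but-3-en-1-yl trifluoromethanesulfonate to give (2S,3S)-2-(but-3-en-1-yl)-2-methyl-3-[(E)-1-Ar-prop-1-en-2-yl]cyclohexan-1-one F1. Mn(dpm)3, PhSiH3 and t-BuOOH in i-PrOH (or Fe(acac)3/PhSiH3 in EtOH) should deliver hydrogen to the terminal CH2, and the C8 radical closes onto C9 as before, the benzylic radical being reduced by a second hydrogen transfer. This returns to the route at 16. It answers premature reduction only; a wrong facial bias would have to be met by separating the C9 epimers.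

2. Step 6 (rhodium conjugate addition). Insertion of the α-methyl enone into the hindered alkenyl–rhodium bond may be so slow that protodeboronation of 7 takes over, or the enantioselectivity may erode. Fallback: copper in place of rhodium, with direct trapping of the enolate. Setting out from 7, iododeboronation (NaOH, I2, retention) gives the alkenyl iodide Ar–CH=C(CH3)I F2. Iodine–lithium exchange (t-BuLi, −78 °C) gives the alkenyllithium F3, and Me2AlCl converts it into the dimethyl(alkenyl)alane F4. Copper-catalysed asymmetric conjugate addition to 8 (Cu(OTf)2 with a chiral phosphoramidite ligand of the appropriate hand) gives the aluminium enolate F5, which is silylated with Me3SiOTf. This returns to the route at 11, and step 7 is then not needed.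

3. Step 9 (alkylation at C5). C-Alkylation of the hindered tetrasubstituted enolate may be sluggish, so that proton transfer (loss of regiocontrol), elimination from 13 or O-alkylation intervene. Fallback: conjugate addition instead of substitution. Setting out from 11, a Mukaiyama–Michael addition to methyl vinyl ketone (Sc(OTf)3 cat., CH2Cl2, −78 °C, aqueous work-up) gives the diketone (2S,3S)-2-methyl-2-(3-oxobutyl)-3-[(E)-1-Ar-prop-1-en-2-yl]cyclohexan-1-one F6, with the same anti approach at C5. NaBH4 reduces both carbonyl groups to the diol F7. CBr4/PPh3 should brominate only the unhindered side-chain carbinol, giving the bromo alcohol F8, and Dess–Martin oxidation of the hindered ring carbinol restores the C4 ketone. This returns to the route at 15.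

**Further compounds**

F1 | step 10 | (2S,3S)-2-(but-3-en-1-yl)-2-methyl-3-[(E)-1-Ar-prop-1-en-2-yl]cyclohexan-1-one | O=C1CCC[C@@H](/C(C)=C/c2cc(CO[Si](C(C)C)(C(C)C)C(C)C)cc(O[Si](C(C)C)(C(C)C)C(C)C)c2OCOC)[C@]1(C)CCC=C
F2 | step 6 | 1-[(E)-2-iodoprop-1-en-1-yl]-2-(methoxymethoxy)-3-(triisopropylsilyloxy)-5-[(triisopropylsilyloxy)methyl]benzene (I cis to vinylic H) | C/C(I)=C\c1cc(CO[Si](C(C)C)(C(C)C)C(C)C)cc(O[Si](C(C)C)(C(C)C)C(C)C)c1OCOC
F3 | step 6 | [(Z)-1-Ar-prop-1-en-2-yl]lithium (Li cis to vinylic H) | C/C([Li])=C\c1cc(CO[Si](C(C)C)(C(C)C)C(C)C)cc(O[Si](C(C)C)(C(C)C)C(C)C)c1OCOC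
F4 | step 6 | dimethyl[(E)-1-Ar-prop-1-en-2-yl]alane (Al cis to vinylic H) | C/C([Al](C)C)=C\c1cc(CO[Si](C(C)C)(C(C)C)C(C)C)cc(O[Si](C(C)C)(C(C)C)C(C)C)c1OCOC
F5 | step 6 | dimethylaluminium (3S)-2-methyl-3-[(E)-1-Ar-prop-1-en-2-yl]cyclohex-1-en-1-olate | C[Al](C)OC1=C(C)[C@H](/C(C)=C/c2cc(CO[Si](C(C)C)(C(C)C)C(C)C)cc(O[Si](C(C)C)(C(C)C)C(C)C)c2OCOC)CCC1
F6 | step 9 | (2S,3S)-2-methyl-2-(3-oxobutyl)-3-[(E)-1-Ar-prop-1-en-2-yl]cyclohexan-1-one | O=C1CCC[C@@H](/C(C)=C/c2cc(CO[Si](C(C)C)(C(C)C)C(C)C)cc(O[Si](C(C)C)(C(C)C)C(C)C)c2OCOC)[C@]1(C)CCC(C)=O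
F7 | step 9 | (2S,3S)-2-(3-hydroxybutyl)-2-methyl-3-[(E)-1-Ar-prop-1-en-2-yl]cyclohexan-1-ol (carbinol epimers) | OC1CCC[C@@H](/C(C)=C/c2cc(CO[Si](C(C)C)(C(C)C)C(C)C)cc(O[Si](C(C)C)(C(C)C)C(C)C)c2OCOC)[C@]1(C)CCC(C)O
F8 | step 9 | (2S,3S)-2-(3-bromobutyl)-2-methyl-3-[(E)-1-Ar-prop-1-en-2-yl]cyclohexan-1-ol (epimers at CHOH and CHBr) | OC1CCC[C@@H](/C(C)=C/c2cc(CO[Si](C(C)C)(C(C)C)C(C)C)cc(O[Si](C(C)C)(C(C)C)C(C)C)c2OCOC)[C@]1(C)CCC(C)Br
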